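## Retrosynthetic overview

1. Target 12 ⇒ bis-ester 10 by oxidation of the isopropenyl methyl group (CH3 → CH2OH → CHO, steps 6 and 7). No protecting group is used.
2. 10 ⇒ cis keto-alcohol 5. The C3 ester comes from a Mitsunobu inversion (cis → trans), the side-chain carbinol from asymmetric transfer hydrogenation of the 5-acetyl group, followed by acylation.
3. 5 ⇒ methallyl ether 3 by disconnection of C2–C3. The dihydrofuran ring (ring B) is the only ring to be made; it is closed onto the purchased benzene ring (ring A) by an enantioselective intramolecular carbonyl allylation that starts from an allylic C–H bond. 3 ⇒ phenol 1 + methallyl bromide 2.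
4. Enabling feature: in 3 the O–CH2 carbon (future C2) carries hydrogens that are both allylic to the 2-methylallyl C=C and α to the ether oxygen O1. O1 sits on ring A ortho to the formyl carbon (future C3), so hydrogen abstraction makes C2 the γ-carbon of an aryloxy-allyl nucleophile placed for five-membered ring closure. The allyl methyl group is the latent formyl carbon.

Key step: step 2

Remark: ring atoms are numbered as in 2,3-dihydro-1-benzofuran (O1, C2, C3, C3a, C4–C7, C7a); compound 1 is taken as a catalogue compound, and in step 2 the ligand antipode used is the one that leads to the (2R,3R) alcohol.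

## Route

Step 1
Reactants: 1 5-acetyl-2-hydroxybenzaldehyde; 2 3-bromo-2-methylprop-1-ene (methallyl bromide)
Product: 3 5-acetyl-2-[(2-methylprop-2-en-1-yl)oxy]benzaldehyde
Conditions: K2CO3, DMF, rt
Reagents that add atoms: 3-bromo-2-methylprop-1-ene (compound 2), C=C(C)CBr
Why: Williamson ether synthesis, in which the acidic phenol (activated by the ortho formyl and para acetyl groups) is O-alkylated by the allylic bromide in an SN2 reaction under conditions too mild for aldol condensation; no stereocentre is formed.

Step 2
Reactants: 3 5-acetyl-2-[(2-methylprop-2-en-1-yl)oxy]benzaldehyde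
Product: 5 1-[(2R,3R)-3-hydroxy-2-(prop-1-en-2-yl)-2,3-dihydro-1-benzofuran-5-yl]ethan-1-one (cis), via allyl–CrCl2 species 4 (not isolated)
Conditions: CrCl2 (10 mol %), (3aR,3a'R,8aS,8a'S)-2,2'-(cyclopropane-1,1-diyl)bis(3a,8a-dihydro-8H-indeno[1,2-d]oxazole) (12 mol %), 9-mesityl-10-phenylacridinium tetrafluoroborate (3 mol %), iPr3SiSH (10 mol %), Mg(ClO4)2, degassed CH2Cl2 (0.01 M), 440 nm LEDs, rt
Reagents that add atoms: none
Why: Proposed new method: the photoexcited acridinium oxidises the silanethiol co-catalyst to a thiyl radical, which abstracts one hydrogen of the O–CH2 group (the weakest and most hydridic C–H bond of 3, being both allylic and α to the ether oxygen); the 1-aryloxy-2-methylallyl radical is captured by divalent chromium as the trivalent σ-allylchromium species 4, which adds through its oxygen-bearing γ-carbon to the ortho formyl group, after which protonation of the chromium alkoxide and reduction of trivalent chromium by the acridine radical close both catalytic cycles. The closest known reaction type is the intermolecular photoredox/chromium-catalysed allylation of aldehydes by allylic C–H functionalisation of alkenes, including α-oxygenated allylic positions, which is run enantioselectively with bis(oxazoline)–chromium catalysts, together with intramolecular Nozaki–Hiyama–Kishi allylations; new here are the intramolecular mode and the aryl allyl ether. Ring B is closed by 5-exo-trig attack of C2 on the carbonyl carbon C3 through a bicyclic Zimmerman–Traxler transition state. Because the tether (C3a, C7a, O1) is held planar by ring A, only a cis fusion of the forming five-membered ring onto the six-membered chromium chelate is attainable, which should place the C3 hydroxyl and the C2 isopropenyl group cis; the absolute configuration (2R,3R) is set by the chiral bis(oxazoline) ligand on chromium, which selects the face of the coordinated aldehyde. The step needs site selectivity in hydrogen abstraction (O–CH2 over the methyl group and the formyl C–H, secured by bond strength and polarity matching), chemoselectivity for the aldehyde over the methyl ketone (inherent to allylchromium reagents) and ring closure over intermolecular allyl transfer (secured by dilution).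

Step 3
Reactants: 5 1-[(2R,3R)-3-hydroxy-2-(prop-1-en-2-yl)-2,3-dihydro-1-benzofuran-5-yl]ethan-1-one; 6 3-methylbutanoic acid
Product: 7 (2R,3S)-5-acetyl-2-(prop-1-en-2-yl)-2,3-dihydro-1-benzofuran-3-yl 3-methylbutanoate (trans)
Conditions: PPh3, DIAD, toluene, −20 °C to rt
Reagents that add atoms: 3-methylbutanoic acid (compound 6), CC(C)CC(=O)O
Why: Mitsunobu esterification, in which the oxyphosphonium ion of the benzylic C3 alcohol is displaced by 3-methylbutanoate in an SN2 reaction with inversion, the nucleophile entering from the face away from the cis isopropenyl group, so that (3R) becomes (3S) and the trans ester results, while the 5-acetyl group para to O1 disfavours ionisation at C3.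

Step 4
Reactants: 7 (2R,3S)-5-acetyl-2-(prop-1-en-2-yl)-2,3-dihydro-1-benzofuran-3-yl 3-methylbutanoate
Product: 8 (2R,3S)-5-[(1R)-1-hydroxyethyl]-2-(prop-1-en-2-yl)-2,3-dihydro-1-benzofuran-3-yl 3-methylbutanoate
Conditions: RuCl(p-cymene)[(R,R)-TsDPEN] (1 mol %), HCO2H/Et3N (5:2), EtOAc, 30 °C
Reagents that add atoms: none
Why: Noyori–Ikariya asymmetric transfer hydrogenation, in which the ruthenium hydride of the (R,R)-TsDPEN complex reduces the aryl methyl ketone through the outer-sphere six-membered transition state with CH–π recognition of the arene, which should give the (1R)-carbinol under catalyst control and leave the ester, the 1,1-disubstituted alkene and the ring stereocentres untouched.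

Step 5
Reactants: 8 (2R,3S)-5-[(1R)-1-hydroxyethyl]-2-(prop-1-en-2-yl)-2,3-dihydro-1-benzofuran-3-yl 3-methylbutanoate; 9 3-methylbutanoic anhydride
Product: 10 (1R)-1-[(2R,3S)-3-(3-methylbutanoyloxy)-2-(prop-1-en-2-yl)-2,3-dihydro-1-benzofuran-5-yl]ethyl 3-methylbutanoate
Conditions: DMAP (cat.), Et3N, CH2Cl2, 0 °C to rt
Reagents that add atoms: 3-methylbutanoic anhydride (compound 9), CC(C)CC(=O)OC(=O)CC(C)C
Why: DMAP-catalysed acyl transfer (Steglich-type nucleophilic catalysis) esterifies the secondary alcohol at oxygen under basic conditions, so the (1R) configuration is retained and no other stereocentre is touched.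

Step 6
Reactants: 10 (1R)-1-[(2R,3S)-3-(3-methylbutanoyloxy)-2-(prop-1-en-2-yl)-2,3-dihydro-1-benzofuran-5-yl]ethyl 3-methylbutanoate
Product: 11 (1R)-1-[(2R,3S)-2-(3-hydroxyprop-1-en-2-yl)-3-(3-methylbutanoyloxy)-2,3-dihydro-1-benzofuran-5-yl]ethyl 3-methylbutanoate
Conditions: SeO2 (0.5 equiv), tBuOOH (in decane, 3 equiv), CH2Cl2, 0 °C to rt
Reagents that add atoms: tert-butyl hydroperoxide, CC(C)(C)OO (terminal oxidant; the oxygen atom is passed on by way of SeO2, O=[Se]=O)
Why: Riley-type allylic oxidation, in which an ene reaction of the selenium oxidant at the terminal CH2 with hydrogen transfer from the methyl group (preferred over the hindered C2 methine in 1,1-disubstituted alkenes) and a [2,3]-sigmatropic shift return the 1,1-disubstituted alkene bearing a CH2OH group, under conditions mild enough to spare the benzylic esters and the C2 and C3 centres.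

Step 7
Reactants: 11 (1R)-1-[(2R,3S)-2-(3-hydroxyprop-1-en-2-yl)-3-(3-methylbutanoyloxy)-2,3-dihydro-1-benzofuran-5-yl]ethyl 3-methylbutanoate
Product: 12 (1R)-1-[(2R,3S)-3-(3-methylbutanoyloxy)-2-(3-oxoprop-1-en-2-yl)-2,3-dihydro-1-benzofuran-5-yl]ethyl 3-methylbutanoate (CNP0316116.2)
Conditions: activated MnO2 (excess), CH2Cl2, rt
Reagents that add atoms: none
Why: MnO2 oxidation is selective for primary allylic alcohols and runs under neutral conditions, so the α-substituted acrolein should form without touching the esters or the C2 centre, whose hydrogen is cross-conjugated and not enolisable.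

## Compound list

1 | 5-acetyl-2-hydroxybenzaldehyde | CC(=O)c1ccc(O)c(C=O)c1 | starting material
2 | 3-bromo-2-methylprop-1-ene | C=C(C)CBr | starting material
3 | 5-acetyl-2-[(2-methylprop-2-en-1-yl)oxy]benzaldehyde | CC(=O)c1ccc(OCC(C)=C)c(C=O)c1 | intermediate
4 | σ-allyl–CrCl2 species of 3, trivalent chromium on the terminal CH2 (bis(oxazoline) ligand not drawn, enol ether geometry not fixed) | CC(=O)c1ccc(OC=C(C)C[Cr](Cl)Cl)c(C=O)c1 | intermediate
5 | 1-[(2R,3R)-3-hydroxy-2-(prop-1-en-2-yl)-2,3-dihydro-1-benzofuran-5-yl]ethan-1-one | C=C(C)[C@H]1Oc2ccc(C(C)=O)cc2[C@H]1O | intermediate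
6 | 3-methylbutanoic acid | CC(C)CC(=O)O | starting material
7 | (2R,3S)-5-acetyl-2-(prop-1-en-2-yl)-2,3-dihydro-1-benzofuran-3-yl 3-methylbutanoate | C=C(C)[C@H]1Oc2ccc(C(C)=O)cc2[C@@H]1OC(=O)CC(C)C | intermediate
8 | (2R,3S)-5-[(1R)-1-hydroxyethyl]-2-(prop-1-en-2-yl)-2,3-dihydro-1-benzofuran-3-yl 3-methylbutanoate | C=C(C)[C@H]1Oc2ccc([C@@H](C)O)cc2[C@@H]1OC(=O)CC(C)C | intermediate
9 | 3-methylbutanoic anhydride | CC(C)CC(=O)OC(=O)CC(C)C | starting material
10 | (1R)-1-[(2R,3S)-3-(3-methylbutanoyloxy)-2-(prop-1-en-2-yl)-2,3-dihydro-1-benzofuran-5-yl]ethyl 3-methylbutanoate | C=C(C)[C@H]1Oc2ccc([C@@H](C)OC(=O)CC(C)C)cc2[C@@H]1OC(=O)CC(C)C | intermediate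
11 | (1R)-1-[(2R,3S)-2-(3-hydroxyprop-1-en-2-yl)-3-(3-methylbutanoyloxy)-2,3-dihydro-1-benzofuran-5-yl]ethyl 3-methylbutanoate | C=C(CO)[C@H]1Oc2ccc([C@@H](C)OC(=O)CC(C)C)cc2[C@@H]1OC(=O)CC(C)C | intermediate
12 | (1R)-1-[(2R,3S)-3-(3-methylbutanoyloxy)-2-(3-oxoprop-1-en-2-yl)-2,3-dihydro-1-benzofuran-5-yl]ethyl 3-methylbutanoate | C=C(C=O)[C@H]1Oc2ccc([C@@H](C)OC(=O)CC(C)C)cc2[C@@H]1OC(=O)CC(C)C | target

## Step count and risks

Total step count: 7. Longest linear sequence: 7 steps (from compound 1).

Steps most likely to fail:

**Step 2 (Proposed new method).** Facial control in the bicyclic transition state may be poor. Hydrogen abstraction at the formyl C–H, followed by acyl-radical cyclisation onto the alkene, may compete. Intermolecular allyl transfer may outrun ring closure. The fallback uses known photochemistry and resets the stereocentres afterwards. It sets out from compound 3. A Norrish–Yang photocyclisation (350 nm, degassed benzene; δ-hydrogen abstraction by the excited formyl group and collapse of the 1,5-biradical) should give racemic 1-[3-hydroxy-2-(prop-1-en-2-yl)-2,3-dihydro-1-benzofuran-5-yl]ethan-1-one F1 as a mixture of cis and trans isomers. Oxidation with Dess–Martin periodinane would give 5-acetyl-2-(prop-1-en-2-yl)-1-benzofuran-3(2H)-one F2, whose C2 centre is configurationally labile; it would be used without delay to limit migration of the double bond into conjugation. Asymmetric transfer hydrogenation with RuCl(p-cymene)[(S,S)-TsDPEN] in HCO2H/Et3N should reduce both ketones, the ring ketone under dynamic kinetic resolution to the cis alcohol, giving (1S)-1-[(2R,3R)-3-hydroxy-2-(prop-1-en-2-yl)-2,3-dihydro-1-benzofuran-5-yl]ethan-1-ol F3. A double Mitsunobu esterification with 3-methylbutanoic acid (6), PPh3 and DIAD, inverting both carbinol centres, comes back to the route at compound 10.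

**Step 3.** E2 loss of the C2 hydrogen across C2–C3, driven by aromatisation to the benzofuran, may compete with substitution, and partial ionisation at C3 may erode the inversion. The fallback replaces the SN2 redox condensation by ion-pair substitution steered by the C2 substituent. It sets out from compound 5. Cl3CCN with catalytic DBU in CH2Cl2 at 0 °C should give (2R,3R)-5-acetyl-2-(prop-1-en-2-yl)-2,3-dihydro-1-benzofuran-3-yl 2,2,2-trichloroethanimidate F4. Warming F4 with 3-methylbutanoic acid (6) in toluene without promoter should give the ester by collapse of the benzylic ion pair on the face away from the isopropenyl group, and comes back to the route at compound 7.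

**Step 6.** The ene reaction may take place at the C2 methine instead of the methyl group, oxidation may run on unevenly to the aldehyde stage, and the acidic selenium species may promote loss of the benzylic esters. The fallback avoids selenium oxidants at oxygen. It sets out from compound 10. Ene-type allylic chlorination (N-chlorosuccinimide, catalytic PhSeCl, CH2Cl2, rt) should give (1R)-1-[(2R,3S)-2-(3-chloroprop-1-en-2-yl)-3-(3-methylbutanoyloxy)-2,3-dihydro-1-benzofuran-5-yl]ethyl 3-methylbutanoate F5. Ganem oxidation of the allylic chloride with trimethylamine N-oxide in DMSO at rt comes back to the route at compound 12, so that step 7 is not needed.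

## Further compounds

F1 | step 2 | racemic 1-[3-hydroxy-2-(prop-1-en-2-yl)-2,3-dihydro-1-benzofuran-5-yl]ethan-1-one (cis/trans mixture) | C=C(C)C1Oc2ccc(C(C)=O)cc2C1O
F2 | step 2 | 5-acetyl-2-(prop-1-en-2-yl)-1-benzofuran-3(2H)-one (racemic, C2 labile) | C=C(C)C1Oc2ccc(C(C)=O)cc2C1=O
F3 | step 2 | (1S)-1-[(2R,3R)-3-hydroxy-2-(prop-1-en-2-yl)-2,3-dihydro-1-benzofuran-5-yl]ethan-1-ol | C=C(C)[C@H]1Oc2ccc([C@H](C)O)cc2[C@H]1O
F4 | step 3 | (2R,3R)-5-acetyl-2-(prop-1-en-2-yl)-2,3-dihydro-1-benzofuran-3-yl 2,2,2-trichloroethanimidate | C=C(C)[C@H]1Oc2ccc(C(C)=O)cc2[C@H]1OC(=N)C(Cl)(Cl)Cl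
F5 | step 6 | (1R)-1-[(2R,3S)-2-(3-chloroprop-1-en-2-yl)-3-(3-methylbutanoyloxy)-2,3-dihydro-1-benzofuran-5-yl]ethyl 3-methylbutanoate | C=C(CCl)[C@H]1Oc2ccc([C@@H](C)OC(=O)CC(C)C)cc2[C@@H]1OC(=O)CC(C)C
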